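**Plenty left.** The dusk run still holds 76.1% of its electrophile at 40.0 min, target 24.9% covers what has gone, and yet the run has slowed.

the same everywhere: electrophile 0.20 M
- spring: nucleophile 0.21 M; run made earlier
- dusk: nucleophile 0.28 M; run made earlier
- alder: nucleophile 0.260 M; time 1.0 h
- ash: nucleophile 0.390 M; time 1.0 h

| run | time / min | electrophile / % | target / % |
|---|---|---|---|
| spring | 8.00 | 94.8 | 4.7 |
| spring | 15.0 | 90.8 | 9.2 |
| spring | 20.0 | 88.3 | 11.7 |
| spring | 30.0 | 84.4 | 15.8 |
| spring | 40.0 | 81.0 | 18.5 |
| dusk | 8.00 | 92.7 | 7.4 |
| dusk | 15.0 | 87.6 | 12.5 |
| dusk | 20.0 | 84.1 | 15.4 |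
| dusk | 30.0 | 79.8 | 20.7 |
| dusk | 40.0 | 76.1 | 24.9 |

(readings scatter by 0.3 percentage points)



1. part of the electrophile that has reacted at the end, alder
2. part of the electrophile that has reacted at the end, ash
3. what raising the concentration of nucleophile from its lowest to its highest value here does to the part of the electrophile that has reacted (changes below 5 percentage points count as none) (it rises / it falls / no change)

**Two readings.** Suppose one nucleophile goes with each electrophile. The integrated second-order law, called the clock G here, is then G = ln[(c(nucleophile)/its charge) / (c(electrophile)/its charge)] / (nucleophile charge − electrophile charge). It counts the leftovers and should rise evenly with time. At 40.0 min the spring run reads 1.11 M⁻¹ and the dusk run 1.07 M⁻¹, close together despite different charges. Their mean at 20.0 min is 0.643 M⁻¹, but the next stretch of equal length adds less, 0.447 M⁻¹.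

**My reckoning.** The second stretch is a share 0.698 of the first, as read. If the next stretch shrinks by the same share, the clock reading at 1.0 h is 1.41 M⁻¹. With r = exp(G × charge difference), the part reacted is (nucleophile charge)(r − 1) / (r × nucleophile charge − electrophile charge). That gives alder 27.6% and ash 38.6%.

**The forecast.** Noting that “the reaction is slowing faster than simple second-order kinetics predict”, the forecast gives alder 28.5% and ash 40%, a little higher than my figures, and for the trend: it rises.

**The flask.** Alder reaches 29.1% and ash 40.8%; the trend is it rises, by 12 percentage points.

    nucleophile + acid set free ⇌ protonated nucleophile, settled at all times (K = 7600 M⁻¹)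
    electrophile + nucleophile → acid set free + target (k = 0.0370 M⁻¹ min⁻¹)
    nucleophile ⇌ dormant form (K = 0.480, k = 0.00940 min⁻¹)

**One neighbour.** The clock figures fall short by 1.5 points for alder and 2.2 points for ash. The neighbouring flask is alder charged with 1.0 M of nucleophile; the same clock gives it 72.2%. That neighbouring flask reaches 76.5%.

The runs are calculated from invented constants, and the scatter is random.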